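**Retrosynthetic overview**

1. Feature: in the 2,3-dihydrobenzofuran, the benzo carbon C7a of ring D (bonded to O1) is para to C5, which carries the propenal. With that chain cut back to a formyl group (C=C by Wittig), the O1–C7a aryl ether bond is an SNAr site, so the five-membered O-ring is opened there to a syn 1-(ring C aryl)-2-(ortho-fluoroaryl)propane-1,3-diol.
2. That syn fluoro diol comes from an auxiliary-controlled syn aldol between a ring D arylacetyl imide and O-allyl syringaldehyde (sets C2 and C3), then imide reduction and silylation of the primary hydroxyl.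
3. Both erythro arylglycerol β-aryl ether units are cut at C7–C8 (aryloxyacetyl imide plus aryl aldehyde: syn aldol, then Mitsunobu inversion of the carbinol carbon). The cut at C7'–C8' divides the target into a ring C/D aryloxyacetyl imide and a ring A/B aldehyde.
4. The ring A/B aldehyde is made the same way from 4-bromo-2,6-dimethoxyphenol and O-silyl vanillin; the bromide later becomes the formyl group.
5. Ring order: the four benzene rings are bought; the dihydrofuran ring is the only ring formed, before either arylglycerol unit is attached.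

Key step: step 10

**Remarks on the chemistry (assumptions)**

- Locants: dihydrobenzofuran O1, C2 (bears ring C), C3 (bears CH2OH), C3a, C4–C7, C7a (ring D). Unit between rings A and B: C7 (carbinol), C8 (aryloxy carbon), C9 (CH2OH). Unit between rings B and C: C7', C8', C9'.
- The target is trans-(2R,3S) in the dihydrofuran and (7R,8S), (7'R,8'S) in the two arylglycerol units. These units are erythro, which is the anti relationship of an aldol product, so each is made by a syn aldol followed by inversion of the carbinol carbon.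
- The ring C phenol is carried as an allyl ether (removable by zerovalent palladium without acid). The primary oxygen of the key-step precursor is carried as a triisopropylsilyl ether (resists O-to-O silyl shift under base).
- 4-Fluoro-3-methoxybenzaldehyde, syringaldehyde, vanillin, 4-bromo-2,6-dimethoxyphenol and (R)-4-benzyl-1,3-oxazolidin-2-one are taken as commercial.

**Route**

Step 1
Reactants: 1 4-fluoro-3-methoxybenzaldehyde
Product: 2 2-(4-fluoro-3-methoxyphenyl)-1,3-dioxolane
Conditions: HOCH2CH2OH, p-TsOH·H2O (cat.), toluene, reflux, Dean–Stark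
Reagents that add atoms: ethylene glycol, OCCO
Why: Acid-catalysed acetalisation with azeotropic removal of water masks the formyl group against the organolithium, boron triflate and hydride steps ahead.

Step 2
Reactants: 2 2-(4-fluoro-3-methoxyphenyl)-1,3-dioxolane
Product: 4 2-[4-fluoro-3-methoxy-5-(prop-2-en-1-yl)phenyl]-1,3-dioxolane, via aryllithium 3 (not isolated)
Conditions: n-BuLi, PMDTA, THF, −78 °C; CuBr·SMe2 (cat.), allyl bromide, −78 to −30 °C
Reagents that add atoms: allyl bromide, C=CCBr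
Why: Directed ortho-metalation in which the triamine-complexed base responds to C–H acidity and not to chelation, so the hydrogen next to fluorine (H-5) should be removed in preference to H-2 between methoxy and acetal, and copper-catalysed allylation at low temperature should outrun loss of LiF.

Step 3
Reactants: 4 2-[4-fluoro-3-methoxy-5-(prop-2-en-1-yl)phenyl]-1,3-dioxolane
Product: 5 [5-(1,3-dioxolan-2-yl)-2-fluoro-3-methoxyphenyl]acetic acid
Conditions: KMnO4 (cat.), NaIO4, K2CO3, t-BuOH/H2O, rt; citric acid to pH 4–5 at 0 °C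
Reagents that add atoms: sodium periodate, [Na+].[O-]I(=O)(=O)=O; water, O
Why: Lemieux–von Rudloff oxidative cleavage takes the terminal alkene directly to the acid one carbon shorter, and the carbonate-buffered medium should leave the dioxolane intact.

Step 4
Reactants: 5 [5-(1,3-dioxolan-2-yl)-2-fluoro-3-methoxyphenyl]acetic acid; 6 (R)-4-benzyl-1,3-oxazolidin-2-one
Product: 8 (R)-4-benzyl-3-{[5-(1,3-dioxolan-2-yl)-2-fluoro-3-methoxyphenyl]acetyl}-1,3-oxazolidin-2-one, via mixed pivalic anhydride 7 (not isolated)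
Conditions: t-BuCOCl, Et3N, THF, −20 °C; then LiCl, 6, rt
Reagents that add atoms: none
Why: N-acylation of the oxazolidinone through the mixed pivalic anhydride with LiCl/Et3N activation is a standard mild imide synthesis that needs no strong base near the fluoroarene or the acetal.

Step 5
Reactants: 9 syringaldehyde
Product: 10 4-(allyloxy)-3,5-dimethoxybenzaldehyde
Conditions: allyl bromide, K2CO3, DMF, 60 °C
Reagents that add atoms: allyl bromide, C=CCBr
Why: Williamson etherification gives a phenol protecting group that should stand boron triflate, hydride, mild acid and carbonate base and can later be removed without acid.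

Step 6
Reactants: 8 ring D arylacetyl imide; 10 4-(allyloxy)-3,5-dimethoxybenzaldehyde
Product: 12 (R)-4-benzyl-3-[(2R,3R)-3-(4-allyloxy-3,5-dimethoxyphenyl)-2-[5-(1,3-dioxolan-2-yl)-2-fluoro-3-methoxyphenyl]-3-hydroxypropanoyl]-1,3-oxazolidin-2-one, via boron enolate 11 (not isolated)
Conditions: Bu2BOTf, i-Pr2NEt, CH2Cl2, −78 to 0 °C; 10, −78 to 0 °C; pH 7 buffer, MeOH, H2O2, 0 °C
Reagents that add atoms: none
Why: Evans syn aldol in which the (Z)-boron enolate reacts through a Zimmerman–Traxler chair on the enolate face away from the benzyl group of the (R)-auxiliary, setting the carbinol carbon (future C2, R) and the α-carbon (future C3) in the syn relationship.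

Step 7
Reactants: 12 syn aldol adduct
Product: 13 (1R,2S)-1-(4-allyloxy-3,5-dimethoxyphenyl)-2-[5-(1,3-dioxolan-2-yl)-2-fluoro-3-methoxyphenyl]propane-1,3-diol
Conditions: LiBH4, MeOH (1 equiv), THF, 0 °C
Reagents that add atoms: none
Why: Reductive cleavage of the acyl oxazolidinone by borohydride gives the primary alcohol without touching the stereocentres, and once the acyl carbon is reduced a retro-aldol is no longer possible.

Step 8
Reactants: 13 syn diol
Product: 14 (1R,2S)-1-(4-allyloxy-3,5-dimethoxyphenyl)-2-[5-(1,3-dioxolan-2-yl)-2-fluoro-3-methoxyphenyl]-3-(triisopropylsilyloxy)propan-1-ol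
Conditions: i-Pr3SiCl, imidazole, DMF, 0 °C to rt
Reagents that add atoms: triisopropylsilyl chloride, CC(C)[Si](Cl)(C(C)C)C(C)C
Why: Sterically controlled silylation selects the primary hydroxyl over the hindered benzylic one, and the bulky silyl group is chosen because it should not shift to the neighbouring alkoxide under base.

Step 9
Reactants: 14 silyl ether acetal
Product: 15 3-[(1R,2S)-1-(4-allyloxy-3,5-dimethoxyphenyl)-1-hydroxy-3-(triisopropylsilyloxy)propan-2-yl]-4-fluoro-5-methoxybenzaldehyde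
Conditions: p-TsOH·H2O (cat.), acetone/H2O (10:1), rt
Reagents that add atoms: water, O
Why: Acid-catalysed acetal hydrolysis should be far faster than ionisation of the benzylic carbinol, which is flanked by two electron-withdrawing β-substituents, so the formyl group is freed with the syn stereochemistry intact.

Step 10
Reactants: 15 syn fluoro aldehyde
Product: 16 (2R,3S)-2-(4-allyloxy-3,5-dimethoxyphenyl)-7-methoxy-3-[(triisopropylsilyloxy)methyl]-2,3-dihydro-1-benzofuran-5-carbaldehyde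
Conditions: Cs2CO3, dry DMF (0.02 M), 70 °C
Reagents that add atoms: none
Why: The carbonate generates the secondary alkoxide of 15 in low concentration; it adds ipso to fluorine at the ring D carbon that becomes C7a, the negative charge of the cyclohexadienyl adduct is taken up by the para formyl group, and loss of fluoride restores the arene (addition–elimination SNAr). The closest known reaction type is the intramolecular SNAr etherification of ortho-fluoroaryl alkanols carrying an ortho or para acceptor, which gives 2,3-dihydrobenzofurans. The ring O1–C2–C3–C3a–C7a closes in the 5-exo-trig mode, the attacked C7a=C7 π bond lying outside the new ring. No stereocentre is created: C2 and C3 come from step 6 and none of their bonds is broken, so the syn diol monoether maps onto the trans-(2R,3S) ring without a benzylic cation that could scramble C2. The step needs O-arylation by the secondary alkoxide alone: its addition to the aldehyde is reversible and unproductive, the primary oxygen is blocked by a silyl group too bulky for a 1,5 shift, and high dilution suppresses intermolecular substitution.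

Step 11
Reactants: 16 dihydrobenzofuran aldehyde
Product: 17 2-[(2R,3S)-2-(4-allyloxy-3,5-dimethoxyphenyl)-7-methoxy-3-[(triisopropylsilyloxy)methyl]-2,3-dihydro-1-benzofuran-5-yl]-1,3-dioxolane
Conditions: Me3SiOCH2CH2OSiMe3, Me3SiOTf (cat.), CH2Cl2, −78 to −20 °C; pyridine
Reagents that add atoms: 1,2-bis(trimethylsilyloxy)ethane, C[Si](C)(C)OCCO[Si](C)(C)C
Why: Silyl-triflate-catalysed acetalisation under aprotic low-temperature conditions masks the aldehyde again for the enolisation and hydride steps without exposing the benzylic aryl ether at C2 to protic acid.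

Step 12
Reactants: 17 allyl ether
Product: 18 4-[(2R,3S)-5-(1,3-dioxolan-2-yl)-7-methoxy-3-[(triisopropylsilyloxy)methyl]-2,3-dihydro-1-benzofuran-2-yl]-2,6-dimethoxyphenol
Conditions: Pd(PPh3)4 (cat.), morpholine, THF, rt
Reagents that add atoms: none
Why: Tsuji–Trost deallylation, in which zerovalent palladium ionises the allyl aryl ether to a π-allyl complex that morpholine traps, frees the ring C phenol under neutral conditions.

Step 13
Reactants: 6 (R)-4-benzyl-1,3-oxazolidin-2-one
Product: 20 (R)-4-benzyl-3-(bromoacetyl)-1,3-oxazolidin-2-one, via lithiated oxazolidinone 19 (not isolated)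
Conditions: n-BuLi, THF, −78 °C; BrCH2COBr, −78 to 0 °C
Reagents that add atoms: bromoacetyl bromide, BrCC(Br)=O
Why: N-acylation of the lithiated oxazolidinone by the acid bromide is faster than displacement at the CH2Br carbon and gives the glycolate-transfer reagent.

Step 14
Reactants: 18 ring C phenol; 20 (R)-4-benzyl-3-(bromoacetyl)-1,3-oxazolidin-2-one
Product: 21 (R)-4-benzyl-3-({4-[(2R,3S)-5-(1,3-dioxolan-2-yl)-7-methoxy-3-[(triisopropylsilyloxy)methyl]-2,3-dihydro-1-benzofuran-2-yl]-2,6-dimethoxyphenoxy}acetyl)-1,3-oxazolidin-2-one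
Conditions: K2CO3, acetone, 40 °C
Reagents that add atoms: none
Why: Williamson etherification by SN2 at the carbonyl-activated CH2Br carbon, which the hindered phenoxide should attack faster than the imide carbonyl.

Step 15
Reactants: 22 4-bromo-2,6-dimethoxyphenol; 20 (R)-4-benzyl-3-(bromoacetyl)-1,3-oxazolidin-2-one
Product: 23 (R)-4-benzyl-3-[(4-bromo-2,6-dimethoxyphenoxy)acetyl]-1,3-oxazolidin-2-one
Conditions: K2CO3, acetone, 40 °C
Reagents that add atoms: none
Why: The same Williamson etherification installs the chiral glycolate unit on the ring B phenol, whose bromine is the latent formyl group.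

Step 16
Reactants: 24 vanillin
Product: 25 3-methoxy-4-(triisopropylsilyloxy)benzaldehyde
Conditions: i-Pr3SiCl, imidazole, DMF, rt
Reagents that add atoms: triisopropylsilyl chloride, CC(C)[Si](Cl)(C(C)C)C(C)C
Why: Silylation of the phenol gives an aryl ether robust toward boron triflate, borohydride and butyllithium that falls in the final fluoride step.

Step 17
Reactants: 23 ring B aryloxyacetyl imide; 25 3-methoxy-4-(triisopropylsilyloxy)benzaldehyde
Product: 27 (R)-4-benzyl-3-[(2R,3S)-2-(4-bromo-2,6-dimethoxyphenoxy)-3-hydroxy-3-[3-methoxy-4-(triisopropylsilyloxy)phenyl]propanoyl]-1,3-oxazolidin-2-one, via boron enolate 26 (not isolated)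
Conditions: Bu2BOTf, i-Pr2NEt, CH2Cl2, −78 to 0 °C; 25, −78 to 0 °C; pH 7 buffer, MeOH, H2O2, 0 °C
Reagents that add atoms: none
Why: Evans syn glycolate aldol through the (Z)-boron enolate and a chair transition state on the face away from the auxiliary benzyl group, which sets C8 in its final configuration and C7 as the syn (threo) epimer to be inverted next.

Step 18
Reactants: 27 syn glycolate adduct
Product: 28 (R)-4-benzyl-3-[(2R,3R)-2-(4-bromo-2,6-dimethoxyphenoxy)-3-[3-methoxy-4-(triisopropylsilyloxy)phenyl]-3-(4-nitrobenzoyloxy)propanoyl]-1,3-oxazolidin-2-one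
Conditions: 4-O2NC6H4CO2H, PPh3, DIAD, THF, 0 °C to rt
Reagents that add atoms: 4-nitrobenzoic acid, OC(=O)c1ccc(cc1)[N+](=O)[O-]
Why: Mitsunobu esterification, in which the carboxylate displaces the alkoxyphosphonium group by SN2, inverts C7 and so turns the syn adduct into the anti (erythro) series; elimination should be held back because allylic strain keeps the imide α-hydrogen in the imide plane.

Step 19
Reactants: 28 inverted 4-nitrobenzoate
Product: 29 (1R,2S)-2-(4-bromo-2,6-dimethoxyphenoxy)-1-[3-methoxy-4-(triisopropylsilyloxy)phenyl]propane-1,3-diol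
Conditions: LiBH4, MeOH, THF, 0 °C to rt
Reagents that add atoms: none
Why: Borohydride reduction cleaves the acyl oxazolidinone to the primary alcohol and the activated benzoate to the free carbinol in one operation, leaving aryl bromide, nitro group of the by-product and aryl silyl ether untouched.

Step 20
Reactants: 29 erythro diol
Product: 30 5-bromo-2-{[(1R,2S)-1,3-bis(tert-butyldimethylsilyloxy)-1-[3-methoxy-4-(triisopropylsilyloxy)phenyl]propan-2-yl]oxy}-1,3-dimethoxybenzene
Conditions: t-BuMe2SiOTf, 2,6-lutidine, CH2Cl2, 0 °C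
Reagents that add atoms: tert-butyldimethylsilyl triflate, CC(C)(C)[Si](C)(C)OS(=O)(=O)C(F)(F)F
Why: Silyl triflate with a hindered pyridine base silylates both the primary and the hindered benzylic hydroxyl, so that no free OH meets butyllithium or boron triflate later.

Step 21
Reactants: 30 bis-silyl ether bromide
Product: 32 4-{[(1R,2S)-1,3-bis(tert-butyldimethylsilyloxy)-1-[3-methoxy-4-(triisopropylsilyloxy)phenyl]propan-2-yl]oxy}-3,5-dimethoxybenzaldehyde, via aryllithium 31 (not isolated)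
Conditions: n-BuLi, THF, −78 °C; DMF, −78 to 0 °C; H2O
Reagents that add atoms: N,N-dimethylformamide, CN(C)C=O
Why: Bromine–lithium exchange followed by formylation with DMF converts the aryl bromide into the ring B aldehyde in a molecule that now carries only ethers and silyl ethers.

Step 22
Reactants: 21 ring C/D aryloxyacetyl imide; 32 ring A/B aldehyde
Product: 34 syn aldol adduct of 21 and 32 with a (2R,3S)-3-hydroxypropanoyl chain on the (R)-oxazolidinone, via boron enolate 33 (not isolated)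
Conditions: Bu2BOTf, i-Pr2NEt, CH2Cl2, −78 to 0 °C; 32, −78 to 0 °C; pH 7 buffer, MeOH, H2O2, 0 °C
Reagents that add atoms: none
Why: The same Evans syn glycolate aldol joins the two halves, the (R)-auxiliary fixing C8' in its final configuration and C7' as the syn epimer, while the amine-buffered boron triflate should spare the cyclic acetal and the silyl ethers.

Step 23
Reactants: 34 syn aldol adduct
Product: 35 4-nitrobenzoate of 34 with inverted C7' and a (2R,3R)-acyl chain
Conditions: 4-O2NC6H4CO2H, PPh3, DIAD, THF, 0 °C to rt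
Reagents that add atoms: 4-nitrobenzoic acid, OC(=O)c1ccc(cc1)[N+](=O)[O-]
Why: Mitsunobu inversion by SN2 displacement of the alkoxyphosphonium group converts the (7'S) carbinol into the (7'R) ester and so gives the second erythro unit.

Step 24
Reactants: 35 inverted 4-nitrobenzoate
Product: 36 erythro (7'R,8'S) diol with ring D as dioxolane and the A/B unit silylated
Conditions: LiBH4, MeOH, THF, 0 °C to rt
Reagents that add atoms: none
Why: Borohydride reduction removes the auxiliary as the C9' primary alcohol and the benzoate as the C7' carbinol at once, with acetal and silyl ethers inert.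

Step 25
Reactants: 36 erythro diol acetal
Product: 37 the corresponding ring D C5 carbaldehyde
Conditions: PPTS, THF/H2O (4:1), 40 °C
Reagents that add atoms: water, O
Why: Hydrolysis of an acetal whose oxocarbenium ion is stabilised by the para ring oxygen O1 should proceed under acid too weak to ionise the benzylic alcohols or the C2 aryl ether.

Step 26
Reactants: 37 ring D aldehyde
Product: 38 the (E)-prop-2-enal at C5 of ring D with all silyl ethers in place
Conditions: Ph3P=CHCHO (1.3 equiv), toluene, 80 °C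
Reagents that add atoms: (triphenylphosphoranylidene)acetaldehyde, O=CC=P(c1ccccc1)(c1ccccc1)c1ccccc1
Why: Wittig olefination with the stabilised formyl ylide gives the E enal by two-carbon extension, and a small excess of ylide limits a second homologation.

Step 27
Reactants: 38 silylated enal
Product: 39 target CNP0192639.1
Conditions: Bu4NF, AcOH, THF, 0 °C to rt
Reagents that add atoms: none
Why: Acetic-acid-buffered fluoride desilylation removes the two tert-butyldimethylsilyl and two triisopropylsilyl groups without base-induced damage to the enal or the phenolic arylglycerol unit.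

**Compound list**

1 | 4-fluoro-3-methoxybenzaldehyde | COc1cc(C=O)ccc1F | starting material
2 | 2-(4-fluoro-3-methoxyphenyl)-1,3-dioxolane | COc1cc(C2OCCO2)ccc1F | intermediate
3 | [5-(1,3-dioxolan-2-yl)-2-fluoro-3-methoxyphenyl]lithium | COc1cc(C2OCCO2)cc([Li])c1F | intermediate
4 | 2-[4-fluoro-3-methoxy-5-(prop-2-en-1-yl)phenyl]-1,3-dioxolane | COc1cc(C2OCCO2)cc(CC=C)c1F | intermediate
5 | [5-(1,3-dioxolan-2-yl)-2-fluoro-3-methoxyphenyl]acetic acid | COc1cc(C2OCCO2)cc(CC(O)=O)c1F | intermediate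
6 | (R)-4-benzyl-1,3-oxazolidin-2-one | O=C1N[C@H](Cc2ccccc2)CO1 | starting material
7 | mixed anhydride of 5 with pivalic acid | COc1cc(C2OCCO2)cc(CC(=O)OC(=O)C(C)(C)C)c1F | intermediate
8 | (R)-4-benzyl-3-{[5-(1,3-dioxolan-2-yl)-2-fluoro-3-methoxyphenyl]acetyl}-1,3-oxazolidin-2-one | COc1cc(C2OCCO2)cc(CC(=O)N2[C@H](Cc3ccccc3)COC2=O)c1F | intermediate
9 | syringaldehyde (4-hydroxy-3,5-dimethoxybenzaldehyde) | COc1cc(C=O)cc(OC)c1O | starting material
10 | 4-(allyloxy)-3,5-dimethoxybenzaldehyde | C=CCOc1c(OC)cc(C=O)cc1OC | intermediate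
11 | (Z)-dibutylboron enolate of 8 | CCCCB(CCCC)O/C(=C\c1cc(C2OCCO2)cc(OC)c1F)N1[C@H](Cc2ccccc2)COC1=O | intermediate
12 | (R)-4-benzyl-3-[(2R,3R)-3-(4-allyloxy-3,5-dimethoxyphenyl)-2-[5-(1,3-dioxolan-2-yl)-2-fluoro-3-methoxyphenyl]-3-hydroxypropanoyl]-1,3-oxazolidin-2-one | C=CCOc1c(OC)cc(cc1OC)[C@H](O)[C@@H](c1cc(C2OCCO2)cc(OC)c1F)C(=O)N1[C@H](Cc2ccccc2)COC1=O | intermediate
13 | (1R,2S)-1-(4-allyloxy-3,5-dimethoxyphenyl)-2-[5-(1,3-dioxolan-2-yl)-2-fluoro-3-methoxyphenyl]propane-1,3-diol | C=CCOc1c(OC)cc(cc1OC)[C@H](O)[C@@H](c1cc(C2OCCO2)cc(OC)c1F)CO | intermediate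
14 | (1R,2S)-1-(4-allyloxy-3,5-dimethoxyphenyl)-2-[5-(1,3-dioxolan-2-yl)-2-fluoro-3-methoxyphenyl]-3-(triisopropylsilyloxy)propan-1-ol | C=CCOc1c(OC)cc(cc1OC)[C@H](O)[C@@H](c1cc(C2OCCO2)cc(OC)c1F)CO[Si](C(C)C)(C(C)C)C(C)C | intermediate
15 | 3-[(1R,2S)-1-(4-allyloxy-3,5-dimethoxyphenyl)-1-hydroxy-3-(triisopropylsilyloxy)propan-2-yl]-4-fluoro-5-methoxybenzaldehyde (key-step precursor) | C=CCOc1c(OC)cc(cc1OC)[C@H](O)[C@@H](c1cc(C=O)cc(OC)c1F)CO[Si](C(C)C)(C(C)C)C(C)C | intermediate
16 | (2R,3S)-2-(4-allyloxy-3,5-dimethoxyphenyl)-7-methoxy-3-[(triisopropylsilyloxy)methyl]-2,3-dihydro-1-benzofuran-5-carbaldehyde (key-step product) | C=CCOc1c(OC)cc(cc1OC)[C@@H]1Oc2c(OC)cc(C=O)cc2[C@H]1CO[Si](C(C)C)(C(C)C)C(C)C | intermediate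
17 | 2-[(2R,3S)-2-(4-allyloxy-3,5-dimethoxyphenyl)-7-methoxy-3-[(triisopropylsilyloxy)methyl]-2,3-dihydro-1-benzofuran-5-yl]-1,3-dioxolane | C=CCOc1c(OC)cc(cc1OC)[C@@H]1Oc2c(OC)cc(C3OCCO3)cc2[C@H]1CO[Si](C(C)C)(C(C)C)C(C)C | intermediate
18 | 4-[(2R,3S)-5-(1,3-dioxolan-2-yl)-7-methoxy-3-[(triisopropylsilyloxy)methyl]-2,3-dihydro-1-benzofuran-2-yl]-2,6-dimethoxyphenol | COc1cc(cc(OC)c1O)[C@@H]1Oc2c(OC)cc(C3OCCO3)cc2[C@H]1CO[Si](C(C)C)(C(C)C)C(C)C | intermediate
19 | N-lithio derivative of 6 | [Li]N1[C@H](Cc2ccccc2)COC1=O | intermediate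
20 | (R)-4-benzyl-3-(bromoacetyl)-1,3-oxazolidin-2-one | BrCC(=O)N1[C@H](Cc2ccccc2)COC1=O | intermediate
21 | (R)-4-benzyl-3-({4-[(2R,3S)-5-(1,3-dioxolan-2-yl)-7-methoxy-3-[(triisopropylsilyloxy)methyl]-2,3-dihydro-1-benzofuran-2-yl]-2,6-dimethoxyphenoxy}acetyl)-1,3-oxazolidin-2-one | O=C(COc1c(OC)cc(cc1OC)[C@@H]1Oc2c(OC)cc(C3OCCO3)cc2[C@H]1CO[Si](C(C)C)(C(C)C)C(C)C)N1[C@H](Cc2ccccc2)COC1=O | intermediate
22 | 4-bromo-2,6-dimethoxyphenol | COc1cc(Br)cc(OC)c1O | starting material
23 | (R)-4-benzyl-3-[(4-bromo-2,6-dimethoxyphenoxy)acetyl]-1,3-oxazolidin-2-one | O=C(COc1c(OC)cc(Br)cc1OC)N1[C@H](Cc2ccccc2)COC1=O | intermediate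
24 | vanillin (4-hydroxy-3-methoxybenzaldehyde) | COc1cc(C=O)ccc1O | starting material
25 | 3-methoxy-4-(triisopropylsilyloxy)benzaldehyde | COc1cc(C=O)ccc1O[Si](C(C)C)(C(C)C)C(C)C | intermediate
26 | (Z)-dibutylboron enolate of 23 | CCCCB(CCCC)O/C(=C\Oc1c(OC)cc(Br)cc1OC)N1[C@H](Cc2ccccc2)COC1=O | intermediate
27 | (R)-4-benzyl-3-[(2R,3S)-2-(4-bromo-2,6-dimethoxyphenoxy)-3-hydroxy-3-[3-methoxy-4-(triisopropylsilyloxy)phenyl]propanoyl]-1,3-oxazolidin-2-one | COc1cc(ccc1O[Si](C(C)C)(C(C)C)C(C)C)[C@H](O)[C@H](C(=O)N1[C@H](Cc2ccccc2)COC1=O)Oc1c(OC)cc(Br)cc1OC | intermediate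
28 | (R)-4-benzyl-3-[(2R,3R)-2-(4-bromo-2,6-dimethoxyphenoxy)-3-[3-methoxy-4-(triisopropylsilyloxy)phenyl]-3-(4-nitrobenzoyloxy)propanoyl]-1,3-oxazolidin-2-one | COc1cc(ccc1O[Si](C(C)C)(C(C)C)C(C)C)[C@@H](OC(=O)c1ccc(cc1)[N+](=O)[O-])[C@H](C(=O)N1[C@H](Cc2ccccc2)COC1=O)Oc1c(OC)cc(Br)cc1OC | intermediate
29 | (1R,2S)-2-(4-bromo-2,6-dimethoxyphenoxy)-1-[3-methoxy-4-(triisopropylsilyloxy)phenyl]propane-1,3-diol | COc1cc(ccc1O[Si](C(C)C)(C(C)C)C(C)C)[C@@H](O)[C@H](CO)Oc1c(OC)cc(Br)cc1OC | intermediate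
30 | 5-bromo-2-{[(1R,2S)-1,3-bis(tert-butyldimethylsilyloxy)-1-[3-methoxy-4-(triisopropylsilyloxy)phenyl]propan-2-yl]oxy}-1,3-dimethoxybenzene | COc1cc(ccc1O[Si](C(C)C)(C(C)C)C(C)C)[C@@H](O[Si](C)(C)C(C)(C)C)[C@H](CO[Si](C)(C)C(C)(C)C)Oc1c(OC)cc(Br)cc1OC | intermediate
31 | aryllithium from 30 (Li in place of Br on ring B) | COc1cc(ccc1O[Si](C(C)C)(C(C)C)C(C)C)[C@@H](O[Si](C)(C)C(C)(C)C)[C@H](CO[Si](C)(C)C(C)(C)C)Oc1c(OC)cc([Li])cc1OC | intermediate
32 | 4-{[(1R,2S)-1,3-bis(tert-butyldimethylsilyloxy)-1-[3-methoxy-4-(triisopropylsilyloxy)phenyl]propan-2-yl]oxy}-3,5-dimethoxybenzaldehyde | COc1cc(ccc1O[Si](C(C)C)(C(C)C)C(C)C)[C@@H](O[Si](C)(C)C(C)(C)C)[C@H](CO[Si](C)(C)C(C)(C)C)Oc1c(OC)cc(C=O)cc1OC | intermediate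
33 | (Z)-dibutylboron enolate of 21 | CCCCB(CCCC)O/C(=C\Oc1c(OC)cc(cc1OC)[C@@H]1Oc2c(OC)cc(C3OCCO3)cc2[C@H]1CO[Si](C(C)C)(C(C)C)C(C)C)N1[C@H](Cc2ccccc2)COC1=O | intermediate
34 | (R)-4-benzyl-3-acyl-1,3-oxazolidin-2-one whose acyl group is (2R,3S)-3-hydroxypropanoyl bearing on C2 (C8') the ring C aryloxy group of 21 and on C3 (C7') the ring B aryl group of 32 | COc1cc(ccc1O[Si](C(C)C)(C(C)C)C(C)C)[C@@H](O[Si](C)(C)C(C)(C)C)[C@H](CO[Si](C)(C)C(C)(C)C)Oc1c(OC)cc(cc1OC)[C@H](O)[C@H](C(=O)N1[C@H](Cc2ccccc2)COC1=O)Oc1c(OC)cc(cc1OC)[C@@H]1Oc2c(OC)cc(C3OCCO3)cc2[C@H]1CO[Si](C(C)C)(C(C)C)C(C)C | intermediate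
35 | 4-nitrobenzoate of 34 with inverted C7' ((2R,3R)-acyl chain) | COc1cc(ccc1O[Si](C(C)C)(C(C)C)C(C)C)[C@@H](O[Si](C)(C)C(C)(C)C)[C@H](CO[Si](C)(C)C(C)(C)C)Oc1c(OC)cc(cc1OC)[C@@H](OC(=O)c1ccc(cc1)[N+](=O)[O-])[C@H](C(=O)N1[C@H](Cc2ccccc2)COC1=O)Oc1c(OC)cc(cc1OC)[C@@H]1Oc2c(OC)cc(C3OCCO3)cc2[C@H]1CO[Si](C(C)C)(C(C)C)C(C)C | intermediate
36 | (1R,2S)-1-[4-({(1R,2S)-1,3-bis(tert-butyldimethylsilyloxy)-1-[3-methoxy-4-(triisopropylsilyloxy)phenyl]propan-2-yl}oxy)-3,5-dimethoxyphenyl]-2-{4-[(2R,3S)-5-(1,3-dioxolan-2-yl)-7-methoxy-3-[(triisopropylsilyloxy)methyl]-2,3-dihydro-1-benzofuran-2-yl]-2,6-dimethoxyphenoxy}propane-1,3-diol | COc1cc(ccc1O[Si](C(C)C)(C(C)C)C(C)C)[C@@H](O[Si](C)(C)C(C)(C)C)[C@H](CO[Si](C)(C)C(C)(C)C)Oc1c(OC)cc(cc1OC)[C@@H](O)[C@H](CO)Oc1c(OC)cc(cc1OC)[C@@H]1Oc2c(OC)cc(C3OCCO3)cc2[C@H]1CO[Si](C(C)C)(C(C)C)C(C)C | intermediate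
37 | aldehyde from 36: the 1,3-dioxolan-2-yl group on C5 of ring D replaced by CHO | COc1cc(ccc1O[Si](C(C)C)(C(C)C)C(C)C)[C@@H](O[Si](C)(C)C(C)(C)C)[C@H](CO[Si](C)(C)C(C)(C)C)Oc1c(OC)cc(cc1OC)[C@@H](O)[C@H](CO)Oc1c(OC)cc(cc1OC)[C@@H]1Oc2c(OC)cc(C=O)cc2[C@H]1CO[Si](C(C)C)(C(C)C)C(C)C | intermediate
38 | (E)-enal from 37: CHO on C5 of ring D extended to CH=CH–CHO | COc1cc(ccc1O[Si](C(C)C)(C(C)C)C(C)C)[C@@H](O[Si](C)(C)C(C)(C)C)[C@H](CO[Si](C)(C)C(C)(C)C)Oc1c(OC)cc(cc1OC)[C@@H](O)[C@H](CO)Oc1c(OC)cc(cc1OC)[C@@H]1Oc2c(OC)cc(/C=C/C=O)cc2[C@H]1CO[Si](C(C)C)(C(C)C)C(C)C | intermediate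
39 | CNP0192639.1: (E)-3-[(2R,3S)-2-{4-[((1R,2S)-1-{4-[((1R,2S)-1,3-dihydroxy-1-(4-hydroxy-3-methoxyphenyl)propan-2-yl)oxy]-3,5-dimethoxyphenyl}-1,3-dihydroxypropan-2-yl)oxy]-3,5-dimethoxyphenyl}-3-(hydroxymethyl)-7-methoxy-2,3-dihydro-1-benzofuran-5-yl]prop-2-enal | COc1cc([C@@H](O)[C@H](CO)Oc2c(OC)cc([C@@H](O)[C@H](CO)Oc3c(OC)cc([C@@H]4Oc5c(OC)cc(/C=C/C=O)cc5[C@H]4CO)cc3OC)cc2OC)ccc1O | target

**Totals and risks**

Total step count: 27. Longest linear sequence: 18 steps (steps 1–4, 6–12, 14, 22–27).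

Steps most likely to fail:

1. Step 10. The closure may lag behind base-induced consumption of the free aldehyde, or a slow 1,5 shift of silicon may free the primary alkoxide for the competing closure. The fallback changes the activating group so that a strong base can be used at low temperature. It sets out from 15: oxidative amination with I2 and aqueous NH3 in THF converts the formyl group into the nitrile, 3-[(1R,2S)-1-(4-allyloxy-3,5-dimethoxyphenyl)-1-hydroxy-3-(triisopropylsilyloxy)propan-2-yl]-4-fluoro-5-methoxybenzonitrile F2. Stoichiometric KN(SiMe3)2 in THF at −40 to 0 °C then effects the cyano-activated SNAr closure to (2R,3S)-2-(4-allyloxy-3,5-dimethoxyphenyl)-7-methoxy-3-[(triisopropylsilyloxy)methyl]-2,3-dihydro-1-benzofuran-5-carbonitrile F3. Reduction with i-Bu2AlH in toluene at −78 °C and hydrolysis of the aldimine returns to the route at 16.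

2. Step 23. The activated carbinol may eliminate toward the α-aryloxy enoyl imide, or the electron-rich benzylic position may ionise so that substitution is not cleanly invertive. The fallback replaces substitution by oxidation and chelation-controlled reduction. It sets out from 34: LiBH4 gives the threo diol, the (7'S,8'S) diastereomer of 36 F4. Et3SiCl and imidazole at −20 °C cap the primary hydroxyl as the triethylsilyl ether of the threo diol F5. Dess–Martin periodinane with NaHCO3 gives the aryl ketone at C7' F6. Zn(BH4)2 in Et2O at −20 °C should then reduce it under Cram-chelate control (zinc bridging the carbonyl and aryloxy oxygens, hydride entering past H-8') to the erythro alcohol, the 9'-O-triethylsilyl ether of 36 F7. Aqueous PPTS in THF removes the triethylsilyl group together with the dioxolane and returns to the route at 37.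

3. Step 2. Deprotonation may occur at the position between methoxy and acetal, or the ortho-fluoroaryllithium may lose LiF before it is allylated. The fallback avoids an aryl anion. It sets out from 2: iridium-catalysed C–H borylation ([Ir(OMe)(cod)]2, 4,4'-di-tert-butyl-2,2'-bipyridine, bis(pinacolato)diboron, THF, 60 °C) is sterically directed to the only C–H flanked by fluorine and hydrogen. This gives 2-[5-(1,3-dioxolan-2-yl)-2-fluoro-3-methoxyphenyl]-4,4,5,5-tetramethyl-1,3,2-dioxaborolane F1. Suzuki–Miyaura allylation with allyl bromide (Pd(PPh3)4, K2CO3, THF/H2O, 60 °C) returns to the route at 4.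

**Further compounds**

F1 | step 2 | 2-[5-(1,3-dioxolan-2-yl)-2-fluoro-3-methoxyphenyl]-4,4,5,5-tetramethyl-1,3,2-dioxaborolane | COc1cc(C2OCCO2)cc(B3OC(C)(C)C(C)(C)O3)c1F
F2 | step 10 | 3-[(1R,2S)-1-(4-allyloxy-3,5-dimethoxyphenyl)-1-hydroxy-3-(triisopropylsilyloxy)propan-2-yl]-4-fluoro-5-methoxybenzonitrile | C=CCOc1c(OC)cc(cc1OC)[C@H](O)[C@@H](c1cc(C#N)cc(OC)c1F)CO[Si](C(C)C)(C(C)C)C(C)C
F3 | step 10 | (2R,3S)-2-(4-allyloxy-3,5-dimethoxyphenyl)-7-methoxy-3-[(triisopropylsilyloxy)methyl]-2,3-dihydro-1-benzofuran-5-carbonitrile | C=CCOc1c(OC)cc(cc1OC)[C@@H]1Oc2c(OC)cc(C#N)cc2[C@H]1CO[Si](C(C)C)(C(C)C)C(C)C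
F4 | step 23 | threo diol, the (7'S,8'S) diastereomer of 36 | COc1cc(ccc1O[Si](C(C)C)(C(C)C)C(C)C)[C@@H](O[Si](C)(C)C(C)(C)C)[C@H](CO[Si](C)(C)C(C)(C)C)Oc1c(OC)cc(cc1OC)[C@H](O)[C@H](CO)Oc1c(OC)cc(cc1OC)[C@@H]1Oc2c(OC)cc(C3OCCO3)cc2[C@H]1CO[Si](C(C)C)(C(C)C)C(C)C
F5 | step 23 | 9'-O-triethylsilyl ether of the threo diol | COc1cc(ccc1O[Si](C(C)C)(C(C)C)C(C)C)[C@@H](O[Si](C)(C)C(C)(C)C)[C@H](CO[Si](C)(C)C(C)(C)C)Oc1c(OC)cc(cc1OC)[C@H](O)[C@H](CO[Si](CC)(CC)CC)Oc1c(OC)cc(cc1OC)[C@@H]1Oc2c(OC)cc(C3OCCO3)cc2[C@H]1CO[Si](C(C)C)(C(C)C)C(C)C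
F6 | step 23 | C7' aryl ketone with (8'S) aryloxy carbon and 9'-O-triethylsilyl group | COc1cc(ccc1O[Si](C(C)C)(C(C)C)C(C)C)[C@@H](O[Si](C)(C)C(C)(C)C)[C@H](CO[Si](C)(C)C(C)(C)C)Oc1c(OC)cc(cc1OC)C(=O)[C@H](CO[Si](CC)(CC)CC)Oc1c(OC)cc(cc1OC)[C@@H]1Oc2c(OC)cc(C3OCCO3)cc2[C@H]1CO[Si](C(C)C)(C(C)C)C(C)C
F7 | step 23 | erythro (7'R,8'S) alcohol, the 9'-O-triethylsilyl ether of 36 | COc1cc(ccc1O[Si](C(C)C)(C(C)C)C(C)C)[C@@H](O[Si](C)(C)C(C)(C)C)[C@H](CO[Si](C)(C)C(C)(C)C)Oc1c(OC)cc(cc1OC)[C@@H](O)[C@H](CO[Si](CC)(CC)CC)Oc1c(OC)cc(cc1OC)[C@@H]1Oc2c(OC)cc(C3OCCO3)cc2[C@H]1CO[Si](C(C)C)(C(C)C)C(C)C
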